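## The problem

Carbons are numbered C1 (alkyne CH) to C15 (CH3) along the chain; the ring oxygen joins C7 and C12.

The target is a 2,7-trans-disubstituted oxepane with six stereocentres: the ether carbons C7 and C12, the ring chlorohydrin C9(Cl)/C10(OH) and the exocyclic halides C6(Cl) and C13(Br). It also carries a (Z)-enyne at C1–C4. A seven-membered ether closes poorly by C–O bond formation, and the trans relationship across the oxygen cannot be relayed from one α-carbon to the other. Both exocyclic halides are threo to the ring oxygen, so they must come from anti alcohols by inversion next to an ether oxygen that can participate. The ring chlorohydrin lies between two nearly identical neighbourhoods, so neither the face of a C9=C10 olefin nor the carbon at which chloride enters is biased by ordinary sterics. The secondary halides, the trans-chlorohydrin (which closes to an epoxide with base) and the (Z)-enyne are fragile and must come late. The enabling feature is a hidden C2 axis through the ring oxygen and the midpoint of C9–C10, which exchanges C7/C12, C8/C11 and C6/C13. With C6 and C13 both as carboxyl carbons and C9=C10 as a cis olefin, the core is a truly C2-symmetric γ,δ-unsaturated diacid: its two carboxyl groups and two olefin faces are homotopic, and each carboxyl sits for 5-exo attack on its nearer olefin carbon (C6 acid on C9, C13 acid on C10).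

## Retrosynthesis

**23 ⇒ 22 ⇒ 18 + 21.** The C3=C4 bond and the two silyl groups are cut last. The (Z)-enyne is the most sensitive unit, and cross-metathesis of the allyl group of 18 with enyne 21 installs it in one step. The forward reaction must give the Z olefin and tolerate three secondary halides.

**18 ⇒ 17 ⇒ 16 ⇒ 15.** The C6–Cl bond is cut to the anti alcohol 17 (inversion), and C5–C6 to aldehyde 16 plus an allyl nucleophile. Ester 15 is the aldehyde precursor. A reagent-controlled allylboration sets C6 in agreement with the substrate's own Felkin–Anh bias.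

**15 ⇒ 14 ⇒ 13 ⇒ 11.** The C9–Cl bond is cut to epoxide 13. Its epoxide C–O bonds are traced to bromolactone 11, in which the lactone oxygen on C9 and the bromide on C10 already define the epoxide face. Methanolysis of 11 gives the epoxide and the C6 methyl ester together.

**11 ⇒ 10 ⇒ 9 ⇒ 7.** The C13–Br bond is cut to alcohol 10 (inversion), the C13 carbinol to ethyl ketone 9 (chelation-controlled reduction through the ring oxygen), and C13–C14 to the free carboxyl of 7. This arm is finished while the other arm and the olefin are masked together as the bromolactone.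

**7 ⇒ 6 (key).** The lactone O–C9 bond and the C10–Br bond are cut. What remains is the C2-symmetric diacid 6, with only two equivalent stereocentres and no differentiation problem. This cut is preferred over any cut in a differentiated oxepene because the symmetry of 6 guarantees that halolactonization has no face, site or regiochemical choice to make. The single product has the two arms told apart (lactone versus free acid) and the C9/C10 face fixed.

**6 ⇒ 5 ⇒ 4 ⇒ 3 ⇒ 1 + 2.** The C9=C10 bond is cut (ring-closing metathesis), then C7–C8 and C11–C12 together (two-directional auxiliary-controlled allylation of a diglycolate), then the two imide bonds. Everything before the key step is two-directional, so each operation does double duty.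

## Roads not taken

**Alternative 1:** the obvious linear route. The cut is C9=C10 in a fully differentiated ring. The forward key step is ring-closing metathesis of diene A1 to oxepene A2; A1 would come from Williamson etherification of a protected chiral homoallylic alcohol with bromoacetic acid and one auxiliary-controlled glycolate allylation. The chosen plan is better for three reasons. First, A1 needs its C12/C13 diad built beforehand and a PMB group carried and removed, which costs about four more steps. Second, the olefin of A2 has two diastereotopic faces flanked by near-identical arms, so epoxidation has no bias and needs a separate directing device. Third, the ether centres are set one at a time, whereas here both are set in one operation and symmetry, not selectivity, delivers single products.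

**Alternative 2:** cut the C12–O bond. The forward key step is 7-exo opening of the trans-epoxide in hydroxy epoxide A3 by the C7 hydroxyl, giving oxepene A4. This requires separate acyclic construction of the C6/C7 diad, the Z olefin and the epoxide stereocentres. Seven-membered closure is slow and competes with 8-endo opening. A4 again poses the unbiased-face problem for the chlorohydrin. The chosen plan avoids all three.

**Alternative 3:** cut C7–C8 by a [3,3] shift. The forward key step is Ireland–Claisen rearrangement of the silyl ketene acetal of vinyl dioxepanone A5 to acid A6; the boat transition state would transfer the C10 configuration to C7 and create the cis olefin. This is stereospecific, but A5 needs a syn-1,3-diol with three stereocentres (about eight steps and a PMB group). The rearrangement through a bicyclo[3.2.2] boat with 1,3-syn substituents is untested for the seven-membered lactone. A6 is still an unsymmetrical acid whose second arm must be unmasked later. The chosen plan reaches the equivalent stage (7) in five steps.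

Key step: step 5

Remark: the stereochemical assignments below assume the usual facial preferences of the named reagents; the face is stated in each case.

## Steps

Step 1
Reactants: 1 2,2'-oxydiacetyl chloride (diglycolyl chloride); 2 (S)-4-benzyloxazolidin-2-one (2.05 equiv)
Product: 3 (4S,4'S)-3,3'-(2,2'-oxydiacetyl)bis(4-benzyloxazolidin-2-one)
Conditions: 2, n-BuLi, THF, −78 °C; then 1, −78 → 0 °C
Reagents that add atoms: none
Why: N-Acylation of the lithiated oxazolidinone by the bis(acid chloride) (Evans imide formation); no stereocentre is formed and the product keeps a C2 axis.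

Step 2
Reactants: 3
Product: 4 (4S,4'S)-3,3'-[(2R,2'R)-2,2'-oxybis(pent-4-enoyl)]bis(4-benzyloxazolidin-2-one)
Conditions: NaHMDS (2.4 equiv), THF, −78 °C; allyl iodide (6 equiv), −78 → −45 °C
Reagents that add atoms: allyl iodide (3-iodoprop-1-ene), C=CCI
Why: Two-directional Evans glycolate alkylation: each chelated (Z)-sodium enolate is allylated on the face away from the benzyl group, which should set C7 and C12 both R. Stereochemical errors end up in the separable unsymmetrical (R,S) diastereomer, so the C2 product should be of very high purity.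

Step 3
Reactants: 4
Product: 5 (4S,4'S)-3,3'-[(2R,7R)-2,3,6,7-tetrahydrooxepine-2,7-dicarbonyl]bis(4-benzyloxazolidin-2-one)
Conditions: Grubbs II (5 mol%), CH2Cl2 (0.005 M), 40 °C
Reagents that add atoms: none
Why: Ring-closing metathesis of the two allyl groups closes the seven-membered ring at C9=C10 with loss of ethene; the ring size enforces the cis olefin and the α,α'-stereocentres are untouched.

Step 4
Reactants: 5
Product: 6 (2R,7R)-2,3,6,7-tetrahydrooxepine-2,7-dicarboxylic acid
Conditions: LiOH, 30% H2O2, THF–H2O (3:1), 0 °C; Na2SO3; then 1 M HCl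
Reagents that add atoms: hydrogen peroxide (acting as lithium hydroperoxide), OO
Why: Hydroperoxide-mediated cleavage of the N-acyl oxazolidinones (exocyclic attack) should release both carboxyl groups without epimerising the α-alkoxy centres and returns the auxiliary.

Step 5
Reactants: 6
Product: 7 (1R,3R,5R,6R)-5-bromo-8-oxo-2,7-dioxabicyclo[4.2.1]nonane-3-carboxylic acid (γ-lactone C6(=O)–O–C9, Br on C10, free acid at C13)
Conditions: NBS (1.05 equiv), NaHCO3 (2.2 equiv), THF, 0 °C, dark; then 1 M HCl
Reagents that add atoms: N-bromosuccinimide, O=C1CCC(=O)N1Br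
Why: NBS forms a bromonium ion on C9=C10 and a carboxylate opens it intramolecularly (bromolactonization, the reaction type long known for cyclohex-3-ene-1-carboxylic acids and other γ,δ-unsaturated acids). The γ-lactone ring is closed in the 5-exo mode: the C6 carboxyl attacks its nearer olefin carbon C9 from the face on which it stands, and bromine ends up anti on C10. Because of the C2 axis of 6 the two olefin faces and the two carboxyl groups are homotopic, so attack of the C13 carboxyl on C10 from the other face gives the identical molecule, and a single product should form without any facial or site selection. C9 (O, R) is fixed by the tether and C10 (Br, R) by the anti opening of the bromonium ion. The only selectivities required are 5-exo over 6-endo closure, which the three-atom tether C6–C7–C8 secures, and mono-reaction, which is guaranteed because there is only one olefin. The product has lost the symmetry in three useful ways at once: the lactone marks C6 as the future enyne arm and leaves the C13 acid free for the bromopropyl arm, the lactone oxygen on C9 fixes the face of the later epoxide (cis to the C7 arm), and the C10 bromide is its leaving group.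

Step 6
Reactants: 7
Product: 9 (1R,3R,5R,6R)-5-bromo-3-propanoyl-2,7-dioxabicyclo[4.2.1]nonan-8-one, via acid chloride 8 (not isolated)
Conditions: (COCl)2, cat. DMF, CH2Cl2, 0 °C → rt, evaporate; then Et2CuLi (from EtLi and CuI), Et2O–THF, −78 °C
Reagents that add atoms: lithium diethylcuprate, [Li+].CC[Cu-]CC
Why: Acid chloride formation (Vilsmeier activation) followed by acylation of a Gilman cuprate stops at the ketone; at −78 °C the γ-lactone and the secondary bromide should not react and C12 is not enolised.

Step 7
Reactants: 9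
Product: 10 (1R,3R,5R,6R)-5-bromo-3-[(1S)-1-hydroxypropyl]-2,7-dioxabicyclo[4.2.1]nonan-8-one
Conditions: Zn(BH4)2, Et2O, −30 → 0 °C
Reagents that add atoms: none
Why: Chelation-controlled (Cram-chelate) reduction: zinc bridges the ketone oxygen and the ring oxygen on C12 and hydride arrives from the side of C12–H, which should give the 12,13-anti (13S) alcohol. The lactone is inert to Zn(BH4)2 at this temperature.

Step 8
Reactants: 10
Product: 11 (1R,3R,5R,6R)-5-bromo-3-[(1R)-1-bromopropyl]-2,7-dioxabicyclo[4.2.1]nonan-8-one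
Conditions: CBr4, (n-Oct)3P, toluene, 70 °C
Reagents that add atoms: carbon tetrabromide, BrC(Br)(Br)Br
Why: Appel bromination; SN2 displacement of the alkoxyphosphonium ion inverts C13 to R (threo to the ring oxygen). It must precede step 9 because a free C13 hydroxyl would open the later epoxide at C10.

Step 9
Reactants: 11
Product: 13 methyl (1R,3R,5R,7S)-5-[(1R)-1-bromopropyl]-4,8-dioxabicyclo[5.1.0]octane-3-carboxylate (epoxide C9–C10 cis to the C7 ester), via bromohydrin ester 12 (not isolated)
Conditions: K2CO3, MeOH, 0 °C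
Reagents that add atoms: methanol, CO
Why: Methanolysis of the strained γ-lactone frees the C9 alkoxide, which displaces the anti C10 bromide (intramolecular Williamson reaction). The epoxide is thereby formed stereospecifically on the face of the C7 ester and C6 becomes a methyl ester.

Step 10
Reactants: 13
Product: 14 methyl (2R,4S,5S,7R)-7-[(1R)-1-bromopropyl]-4-chloro-5-hydroxyoxepane-2-carboxylate
Conditions: LiCl, AcOH, THF, rt
Reagents that add atoms: lithium chloride, [Li+].[Cl-]
Why: Acid-assisted SN2 opening of the epoxide by chloride (halohydrin formation with LiX/AcOH) inverts C9 and should give the trans-chlorohydrin (9S,10S). Attack at C9 should be preferred because its rear side carries only C7–H, whereas the rear side of C10 is screened by the 1,3-syn bromopropyl group on C12; no internal nucleophile is left in the molecule.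

Step 11
Reactants: 14
Product: 15 methyl (2R,4S,5S,7R)-7-[(1R)-1-bromopropyl]-5-[(tert-butyldimethylsilyl)oxy]-4-chlorooxepane-2-carboxylate
Conditions: TBSOTf, 2,6-lutidine, CH2Cl2, −40 → 0 °C
Reagents that add atoms: tert-butyldimethylsilyl trifluoromethanesulfonate, CC(C)(C)[Si](C)(C)OS(=O)(=O)C(F)(F)F
Why: Silylation of the hindered secondary alcohol with the silyl triflate; the ether prevents lactol formation with the C6 aldehyde and competition in step 14, and keeps the chlorohydrin from closing to the epoxide.

Step 12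
Reactants: 15
Product: 16 (2R,4S,5S,7R)-7-[(1R)-1-bromopropyl]-5-[(tert-butyldimethylsilyl)oxy]-4-chlorooxepane-2-carbaldehyde
Conditions: DIBAL-H (1.1 equiv), CH2Cl2, −78 °C; Rochelle salt
Reagents that add atoms: none
Why: Partial reduction of the α-alkoxy ester by DIBAL-H at −78 °C stops at the aldehyde through the chelated tetrahedral aluminate; the aldehyde is used at once to avoid epimerisation at C7.

Step 13
Reactants: 16
Product: 17 (1S)-1-[(2R,4S,5S,7R)-7-[(1R)-1-bromopropyl]-5-[(tert-butyldimethylsilyl)oxy]-4-chlorooxepan-2-yl]but-3-en-1-ol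
Conditions: (−)-Ipc2B(allyl) [(+)-α-pinene series], Et2O, −78 °C; then NaOH, H2O2, 0 °C
Reagents that add atoms: (−)-B-allyldiisopinocampheylborane, C=CCB([C@@H]1C[C@@H]2C[C@H]([C@H]1C)C2(C)C)[C@@H]1C[C@@H]2C[C@H]([C@H]1C)C2(C)C
Why: Brown allylboration; this reagent delivers allyl to the Si face of the aldehyde, which should give the (6S) alcohol, anti to the C7 oxygen as the Felkin–Anh preference of the α-alkoxy aldehyde also demands.

Step 14
Reactants: 17
Product: 18 tert-butyl{[(2R,4S,5S,7R)-2-[(1R)-1-bromopropyl]-5-chloro-7-[(1R)-1-chlorobut-3-en-1-yl]oxepan-4-yl]oxy}dimethylsilane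
Conditions: CCl4, (n-Oct)3P, toluene, 70 °C
Reagents that add atoms: carbon tetrachloride, ClC(Cl)(Cl)Cl
Why: Appel chlorination, an SN2 displacement with inversion, converts the (6S) alcohol into the (6R) chloride, threo to the ring oxygen.

Step 15
Reactants: 19 bromoethene (vinyl bromide); 20 ethynyltri(propan-2-yl)silane
Product: 21 (but-3-en-1-yn-1-yl)tri(propan-2-yl)silane
Conditions: PdCl2(PPh3)2 (2 mol%), CuI (4 mol%), Et2NH, THF, 0 °C → rt
Reagents that add atoms: none
Why: Sonogashira coupling of the vinyl bromide with the terminal alkyne gives the conjugated enyne needed as metathesis partner.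

Step 16
Reactants: 18; 21 (5 equiv)
Product: 22 tert-butyl{[(2R,4S,5S,7R)-2-[(1R)-1-bromopropyl]-5-chloro-7-{(1R,3Z)-1-chloro-6-[tri(propan-2-yl)silyl]hex-3-en-5-yn-1-yl}oxepan-4-yl]oxy}dimethylsilane
Conditions: Grubbs II (10 mol%), benzene, 70 °C
Reagents that add atoms: none
Why: Cross-metathesis of the terminal olefin with a conjugated enyne used in excess; with second-generation ruthenium catalysts this reaction type is known to favour the (Z)-enyne, and the silyl cap keeps the alkyne out of the catalytic cycle.

Step 17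
Reactants: 22
Product: 23 (2R,4S,5S,7R)-2-[(1R)-1-bromopropyl]-5-chloro-7-[(1R,3Z)-1-chlorohex-3-en-5-yn-1-yl]oxepan-4-ol (target)
Conditions: TBAF–AcOH (1:1), THF, 0 → 40 °C
Reagents that add atoms: none
Why: Fluoride cleaves the alkynyl C–Si and the O–Si bonds; buffering with acetic acid should prevent the liberated C10 alkoxide from displacing the anti C9 chloride and avoids base-induced elimination of the halides.

## Compound list

1 | 2,2'-oxydiacetyl chloride | O=C(Cl)COCC(=O)Cl | starting material
2 | (S)-4-benzyloxazolidin-2-one | O=C1N[C@@H](Cc2ccccc2)CO1 | starting material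
3 | (4S,4'S)-3,3'-(2,2'-oxydiacetyl)bis(4-benzyloxazolidin-2-one) | O=C(COCC(=O)N1[C@@H](Cc2ccccc2)COC1=O)N1[C@@H](Cc2ccccc2)COC1=O | intermediate
4 | (4S,4'S)-3,3'-[(2R,2'R)-2,2'-oxybis(pent-4-enoyl)]bis(4-benzyloxazolidin-2-one) | C=CC[C@@H](O[C@H](CC=C)C(=O)N1[C@@H](Cc2ccccc2)COC1=O)C(=O)N1[C@@H](Cc2ccccc2)COC1=O | intermediate
5 | (4S,4'S)-3,3'-[(2R,7R)-2,3,6,7-tetrahydrooxepine-2,7-dicarbonyl]bis(4-benzyloxazolidin-2-one) | O=C([C@H]1C/C=C\C[C@H](C(=O)N2[C@@H](Cc3ccccc3)COC2=O)O1)N1[C@@H](Cc2ccccc2)COC1=O | intermediate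
6 | (2R,7R)-2,3,6,7-tetrahydrooxepine-2,7-dicarboxylic acid | OC(=O)[C@H]1C/C=C\C[C@H](C(=O)O)O1 | intermediate
7 | (1R,3R,5R,6R)-5-bromo-8-oxo-2,7-dioxabicyclo[4.2.1]nonane-3-carboxylic acid | O=C2[C@H]1C[C@@H](O2)[C@H](Br)C[C@H](C(=O)O)O1 | intermediate
8 | (1R,3R,5R,6R)-5-bromo-8-oxo-2,7-dioxabicyclo[4.2.1]nonane-3-carbonyl chloride (not isolated) | O=C2[C@H]1C[C@@H](O2)[C@H](Br)C[C@H](C(=O)Cl)O1 | intermediate
9 | (1R,3R,5R,6R)-5-bromo-3-propanoyl-2,7-dioxabicyclo[4.2.1]nonan-8-one | O=C2[C@H]1C[C@@H](O2)[C@H](Br)C[C@H](C(=O)CC)O1 | intermediate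
10 | (1R,3R,5R,6R)-5-bromo-3-[(1S)-1-hydroxypropyl]-2,7-dioxabicyclo[4.2.1]nonan-8-one | O=C2[C@H]1C[C@@H](O2)[C@H](Br)C[C@H]([C@@H](O)CC)O1 | intermediate
11 | (1R,3R,5R,6R)-5-bromo-3-[(1R)-1-bromopropyl]-2,7-dioxabicyclo[4.2.1]nonan-8-one | O=C2[C@H]1C[C@@H](O2)[C@H](Br)C[C@H]([C@H](Br)CC)O1 | intermediate
12 | methyl (2R,4R,5R,7R)-5-bromo-7-[(1R)-1-bromopropyl]-4-hydroxyoxepane-2-carboxylate (not isolated, present as alkoxide) | COC(=O)[C@H]1C[C@@H](O)[C@H](Br)C[C@H]([C@H](Br)CC)O1 | intermediate
13 | methyl (1R,3R,5R,7S)-5-[(1R)-1-bromopropyl]-4,8-dioxabicyclo[5.1.0]octane-3-carboxylate | COC(=O)[C@H]1C[C@H]2O[C@H]2C[C@H]([C@H](Br)CC)O1 | intermediate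
14 | methyl (2R,4S,5S,7R)-7-[(1R)-1-bromopropyl]-4-chloro-5-hydroxyoxepane-2-carboxylate | COC(=O)[C@H]1C[C@H](Cl)[C@@H](O)C[C@H]([C@H](Br)CC)O1 | intermediate
15 | methyl (2R,4S,5S,7R)-7-[(1R)-1-bromopropyl]-5-[(tert-butyldimethylsilyl)oxy]-4-chlorooxepane-2-carboxylate | COC(=O)[C@H]1C[C@H](Cl)[C@@H](O[Si](C)(C)C(C)(C)C)C[C@H]([C@H](Br)CC)O1 | intermediate
16 | (2R,4S,5S,7R)-7-[(1R)-1-bromopropyl]-5-[(tert-butyldimethylsilyl)oxy]-4-chlorooxepane-2-carbaldehyde | O=C[C@H]1C[C@H](Cl)[C@@H](O[Si](C)(C)C(C)(C)C)C[C@H]([C@H](Br)CC)O1 | intermediate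
17 | (1S)-1-[(2R,4S,5S,7R)-7-[(1R)-1-bromopropyl]-5-[(tert-butyldimethylsilyl)oxy]-4-chlorooxepan-2-yl]but-3-en-1-ol | C=CC[C@H](O)[C@H]1C[C@H](Cl)[C@@H](O[Si](C)(C)C(C)(C)C)C[C@H]([C@H](Br)CC)O1 | intermediate
18 | tert-butyl{[(2R,4S,5S,7R)-2-[(1R)-1-bromopropyl]-5-chloro-7-[(1R)-1-chlorobut-3-en-1-yl]oxepan-4-yl]oxy}dimethylsilane | C=CC[C@@H](Cl)[C@H]1C[C@H](Cl)[C@@H](O[Si](C)(C)C(C)(C)C)C[C@H]([C@H](Br)CC)O1 | intermediate
19 | bromoethene | C=CBr | starting material
20 | ethynyltri(propan-2-yl)silane | C#C[Si](C(C)C)(C(C)C)C(C)C | starting material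
21 | (but-3-en-1-yn-1-yl)tri(propan-2-yl)silane | C=CC#C[Si](C(C)C)(C(C)C)C(C)C | intermediate
22 | tert-butyl{[(2R,4S,5S,7R)-2-[(1R)-1-bromopropyl]-5-chloro-7-{(1R,3Z)-1-chloro-6-[tri(propan-2-yl)silyl]hex-3-en-5-yn-1-yl}oxepan-4-yl]oxy}dimethylsilane | CC(C)[Si](C#C/C=C\C[C@@H](Cl)[C@H]1C[C@H](Cl)[C@@H](O[Si](C)(C)C(C)(C)C)C[C@H]([C@H](Br)CC)O1)(C(C)C)C(C)C | intermediate
23 | (2R,4S,5S,7R)-2-[(1R)-1-bromopropyl]-5-chloro-7-[(1R,3Z)-1-chlorohex-3-en-5-yn-1-yl]oxepan-4-ol | C#C/C=C\C[C@@H](Cl)[C@H]1C[C@H](Cl)[C@@H](O)C[C@H]([C@H](Br)CC)O1 | target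

## Step count and risk

Total step count: 17. Longest linear sequence: 16 (steps 1–14, 16, 17); step 15 prepares the metathesis partner.

**Step 5 (key step).** Symmetry removes any selectivity risk, so the likely failure is interception of the bromonium ion by an external nucleophile, or 6-endo closure, because the carboxylate must fold over a flexible seven-membered ring. The fallback replaces halolactonization by syn-dihydroxylation; it sets out from 6 and comes back at 15. Catalytic OsO4/NMO gives one cis-diol (the faces are homotopic). Only the hydroxyl that is 1,3-cis to a carboxyl can lactonize, which should give the hydroxy lactone acid F1 and again tell the arms apart. Silylation with TBSOTf gives F2. Oxalyl chloride and then Et2CuLi give ketone F3, Zn(BH4)2 gives the anti alcohol F4, and CBr4/(n-Oct)3P gives bromide F5. K2CO3/MeOH opens the lactone to hydroxy ester F6, whose free C9 hydroxyl is converted with inversion by CCl4/(n-Oct)3P into 15. This branch also places O on C10 and Cl on C9 without any regiochemical choice.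

**Step 10.** The likely failure is loss of regioselectivity: chloride attacking C10 instead of C9, since both epoxide carbons are secondary and electronically alike. The fallback replaces kinetic control by a sort-and-recycle loop; it sets out from 13 and comes back at 13. The crude product is treated with catalytic CSA. The wrong regioisomer F7 has its C9 hydroxyl 1,3-cis to the C7 ester and should lactonize to chlorolactone F8, whereas 14 cannot form a γ-lactone. After separation, F8 with K2CO3/MeOH returns epoxide 13 for another pass. If the intrinsic preference were for C10, the dihydroxylation branch described for step 5 reaches 15 without an epoxide.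

**Step 16.** The likely failures are poor Z/E control or catalyst deactivation through alkyne–carbene side reactions of the enyne. The fallback builds the enyne stepwise; it sets out from 18 and comes back at 23. Ozonolysis (O3, then PPh3) gives aldehyde F9. Stork–Zhao olefination (Ph3P+CH2I I−, NaHMDS, THF–DMPU, −78 °C) gives the (Z)-vinyl iodide F10. Sonogashira coupling with trimethylsilylacetylene gives F11, and TBAF–AcOH removes both silyl groups to give 23.

## Further compounds

F1 | step 5 | (1R,3R,5S,6R)-5-hydroxy-8-oxo-2,7-dioxabicyclo[4.2.1]nonane-3-carboxylic acid | O=C2[C@H]1C[C@@H](O2)[C@@H](O)C[C@H](C(=O)O)O1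
F2 | step 5 | (1R,3R,5S,6R)-5-[(tert-butyldimethylsilyl)oxy]-8-oxo-2,7-dioxabicyclo[4.2.1]nonane-3-carboxylic acid | O=C2[C@H]1C[C@@H](O2)[C@@H](O[Si](C)(C)C(C)(C)C)C[C@H](C(=O)O)O1
F3 | step 5 | (1R,3R,5S,6R)-5-[(tert-butyldimethylsilyl)oxy]-3-propanoyl-2,7-dioxabicyclo[4.2.1]nonan-8-one | O=C2[C@H]1C[C@@H](O2)[C@@H](O[Si](C)(C)C(C)(C)C)C[C@H](C(=O)CC)O1
F4 | step 5 | (1R,3R,5S,6R)-5-[(tert-butyldimethylsilyl)oxy]-3-[(1S)-1-hydroxypropyl]-2,7-dioxabicyclo[4.2.1]nonan-8-one | O=C2[C@H]1C[C@@H](O2)[C@@H](O[Si](C)(C)C(C)(C)C)C[C@H]([C@@H](O)CC)O1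
F5 | step 5 | (1R,3R,5S,6R)-3-[(1R)-1-bromopropyl]-5-[(tert-butyldimethylsilyl)oxy]-2,7-dioxabicyclo[4.2.1]nonan-8-one | O=C2[C@H]1C[C@@H](O2)[C@@H](O[Si](C)(C)C(C)(C)C)C[C@H]([C@H](Br)CC)O1
F6 | step 5 | methyl (2R,4R,5S,7R)-7-[(1R)-1-bromopropyl]-5-[(tert-butyldimethylsilyl)oxy]-4-hydroxyoxepane-2-carboxylate | COC(=O)[C@H]1C[C@@H](O)[C@@H](O[Si](C)(C)C(C)(C)C)C[C@H]([C@H](Br)CC)O1
F7 | step 10 | methyl (2R,4R,5R,7R)-7-[(1R)-1-bromopropyl]-5-chloro-4-hydroxyoxepane-2-carboxylate | COC(=O)[C@H]1C[C@@H](O)[C@H](Cl)C[C@H]([C@H](Br)CC)O1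
F8 | step 10 | (1R,3R,5R,6R)-3-[(1R)-1-bromopropyl]-5-chloro-2,7-dioxabicyclo[4.2.1]nonan-8-one | O=C2[C@H]1C[C@@H](O2)[C@H](Cl)C[C@H]([C@H](Br)CC)O1
F9 | step 16 | (3R)-3-{(2R,4S,5S,7R)-7-[(1R)-1-bromopropyl]-5-[(tert-butyldimethylsilyl)oxy]-4-chlorooxepan-2-yl}-3-chloropropanal | O=CC[C@@H](Cl)[C@H]1C[C@H](Cl)[C@@H](O[Si](C)(C)C(C)(C)C)C[C@H]([C@H](Br)CC)O1
F10 | step 16 | tert-butyl{[(2R,4S,5S,7R)-2-[(1R)-1-bromopropyl]-5-chloro-7-[(1R,3Z)-1-chloro-4-iodobut-3-en-1-yl]oxepan-4-yl]oxy}dimethylsilane | I/C=C\C[C@@H](Cl)[C@H]1C[C@H](Cl)[C@@H](O[Si](C)(C)C(C)(C)C)C[C@H]([C@H](Br)CC)O1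
F11 | step 16 | tert-butyl{[(2R,4S,5S,7R)-2-[(1R)-1-bromopropyl]-5-chloro-7-[(1R,3Z)-1-chloro-6-(trimethylsilyl)hex-3-en-5-yn-1-yl]oxepan-4-yl]oxy}dimethylsilane | C[Si](C)(C)C#C/C=C\C[C@@H](Cl)[C@H]1C[C@H](Cl)[C@@H](O[Si](C)(C)C(C)(C)C)C[C@H]([C@H](Br)CC)O1
A1 | alternative 1 | (4S)-4-benzyl-3-[(2R)-2-{[(4R,5S)-5-[(4-methoxybenzyl)oxy]hept-1-en-4-yl]oxy}pent-4-enoyl]-1,3-oxazolidin-2-one | C=CC[C@H]([C@@H](OCc1ccc(OC)cc1)CC)O[C@H](CC=C)C(=O)N1[C@@H](Cc2ccccc2)COC1=O
A2 | alternative 1 | (4S)-4-benzyl-3-[(2R,7R)-7-{(1S)-1-[(4-methoxybenzyl)oxy]propyl}-2,3,6,7-tetrahydrooxepine-2-carbonyl]-1,3-oxazolidin-2-one | O=C([C@H]1C/C=C\C[C@H]([C@@H](OCc2ccc(OC)cc2)CC)O1)N1[C@@H](Cc2ccccc2)COC1=O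
A3 | alternative 2 | (4S,5R,7Z)-9-[(2S,3S)-3-ethyloxiran-2-yl]-4-[(4-methoxybenzyl)oxy]nona-1,7-dien-5-ol | C=CC[C@H](OCc1ccc(OC)cc1)[C@H](O)C/C=C\C[C@@H]1O[C@H]1CC
A4 | alternative 2 | (1S)-1-[(2R,7R)-7-{(1S)-1-[(4-methoxybenzyl)oxy]but-3-en-1-yl}-2,3,6,7-tetrahydrooxepin-2-yl]propan-1-ol | C=CC[C@H](OCc1ccc(OC)cc1)[C@H]1C/C=C\C[C@H]([C@@H](O)CC)O1
A5 | alternative 3 | (5R,7S)-7-ethenyl-5-{(1S)-1-[(4-methoxybenzyl)oxy]propyl}-1,4-dioxepan-2-one | C=C[C@@H]1C[C@H]([C@@H](OCc2ccc(OC)cc2)CC)OCC(=O)O1
A6 | alternative 3 | (2R,7R)-7-{(1S)-1-[(4-methoxybenzyl)oxy]propyl}-2,3,6,7-tetrahydrooxepine-2-carboxylic acid | OC(=O)[C@H]1C/C=C\C[C@H]([C@@H](OCc2ccc(OC)cc2)CC)O1
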